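## The problem

CNP0269971.1 is a biflavonoid ether. A (2S)-flavanone (5-hydroxy, 7-methoxy, 4′-hydroxy) is joined through its C6 oxygen to C4′ of apigenin, and this single diaryl ether is the only link between the halves.

- **The ether bond.** C6 of the flavanone lies between the C5 hydroxyl and the C7 methoxyl. Forming the aryl–O–C6 bond on a finished ring A means a coupling at an electron-rich carbon with two ortho substituents.
- **Ring A.** It is a pentasubstituted benzene with four oxygens of four kinds: free OH at C5, aryl ether at C6, methyl ether at C7 and the ring oxygen at C8a. A symmetrical phloroglucinol-type starting arene would need these told apart afterwards.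
- **The stereocentre.** C2 (S) is the only one. It is benzylic and β to the C4 carbonyl, so no other centre can control it and it must come from a reagent. Once the 5-hydroxy-4-ketone exists, base opens ring C to the chalcone and racemises it.
- **Sensitive groups.** The four phenols do not tolerate oxidants, so they are carried as benzyl ethers and released last under neutral conditions. The flavone C2=C3 bond and the flavanone carbonyl limit how forcing that release may be.
- **The enabling feature.** Ring A is a resorcinol: the C5 and C8a oxygens are meta with C4a between them, and the C6 and C7 oxygens sit on adjacent carbons. A 4-oxy-3-alkoxycyclobutenone (C5, C6, C7, C8) and a ynol ether (C4a, C8a) give exactly this pattern. The C6 oxygen can therefore be attached to an sp3 carbon as a simple alkyl aryl ether before ring A exists.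

## Retrosynthesis

**28 to 27.** The four O–benzyl bonds are cut. Benzyl is chosen because all four phenols can be freed in one neutral hydrogenolysis after the base-sensitive flavanone is in place. Acid-labile or silyl groups would not survive the steps before it. The forward step must spare the flavone double bond and the benzylic C2–O1 bond.

**27 to 25 through 26.** The C4 carbonyl oxygen is removed, leaving flavan 25. A flavan has no base-labile centre and can be closed by substitution at C2. Carrying the ketone into the ring closure would give a β-hydroxy ketone that can eliminate to the chalcone. Forward, a hydride must be taken from C4 only (DDQ, water capture to 26), then the alcohol is oxidised.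

**25 to 24, 23 and 22.** The O1–C2 bond is cut, giving phenol–carbinol 24 for a Mitsunobu closure with inversion, so the carbinol must be (R). Cutting C8a–O1 instead would need an aryl halide at C8a, which the ring construction does not give. Diol 24 comes from the bis-silyl ether 23 by fluoride, and 23 from phenol 22 by benzylation. The benzyl ether at C5 is essential: after desilylation both the C5 and C8a oxygens are ortho to the side chain and either could close a six-membered ring.

**22 to 10 and 17 (key disconnection).** Three ring bonds are cut: C4a–C5, C8–C8a and C5–C6. Ring A disappears, leaving cyclobutenone 10 (C5 to C8, with the aryloxy group on its sp3 carbon) and siloxyalkyne 17 (C8a, C4a and the chain C4–C3–C2).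

- Against the neighbouring cuts (ether coupling on an arene, or acylation of a symmetric phenol), this one never makes the hindered C–O bond on a ring, and it delivers C5–OH free and C8a–O silylated.
- The tether between alkyne and carbinol must be two methylenes. One methylene would lead to a dihydrobenzofuran. An oxygen at the propargylic carbon would return as an ortho-hydroxybenzylic alcohol prone to ionisation.
- Forward, the reaction needs thermal opening of 10 and a single orientation of alkyne addition.

**10 to 5 and 7, then to 1, 3 and 6.** The cyclobutenone bonds C1–C2 and C3–C4 are cut to aryloxyketene 9 (from acid 5 through chloride 8) and methoxyacetylene 7, which is made from chloroacetal 6. Flavone 5 is cut at O1–C2 to chalcone 4, and 4 at its enone double bond to acetophenone 2 and (4-formylphenoxy)acetic acid 3. Acid 3 is commercial, and otherwise one O-alkylation from 4-hydroxybenzaldehyde; it already holds the future C6–O–aryl linkage. Compound 2 is the dibenzyl ether of 1. The forward steps are a Claisen–Schmidt condensation, an oxidative cyclisation and a ketene [2+2] addition of fixed orientation.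

**17 to 11 and 12.** The alkyne C–O bond is cut to terminal alkyne 15 (acetylide oxidation, then silylation). The carbinol C–H bond is cut to ketone 13 (reagent-controlled reduction to 14, then silylation). The C3–C4 bond is cut to 4′-(benzyloxy)acetophenone 11 and propargyl bromide 12. This takes four steps and uses no stereochemical relay; the reducing agent must leave the alkyne alone.

## Roads not taken

**Alternative 1: carbonylative closure of the flavone ring C.** The cut is through the apigenin pyranone (C4–C4a, C3–C4, O1–C2). Forward, 3,5-bis(benzyloxy)-2-iodophenol A1, CO and the aryl alkyne A2 (carrying the silylated (2S,4S)-flavan-4-ol) couple under PdCl2(PPh3)2 and Et2NH to give flavone A3.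

- Merits: late convergence, mild conditions, and C4 of the flavan already at the alcohol level, so no C–H oxidation is needed.
- Weak points: the diaryl ether in A2 must still be made on a 5,7-dimethoxylated ring A, at the hindered position. The key step builds a ring that phloroacetophenone chemistry supplies cheaply. Five-membered closure to an aurone can compete. The C5 and C7 methyl ethers must later be told apart by chelation-controlled cleavage.
- Comparison: from A3 onward the endgame is probably more dependable than the chosen plan's benzannulation and DDQ oxidation. Against that, the chosen plan makes the C6–O bond at an sp3 carbon and delivers the ring A oxygens already differentiated.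

**Alternative 2: folding a pyranone-masked polyketide into flavone ring A.** The cut is C4a–C5 of the apigenin half. Forward, Mg(OMe)2 turns the pyranonyl β-keto ester A4 into a dienolate whose pyranone C3 attacks the ester, giving the 5,7-dihydroxyflavone A5.

- Merits: biomimetic, regiochemistry fixed by the chain, and no protecting groups on the new resorcinol.
- Weak points: it spends the strategic step on the phloroglucinol ring, which can be bought. A4 needs a dianion acylation of a methylpyranone. A5 has two free phenols to re-protect before the flavanone is built on its 4-benzyloxy-2,6-dimethoxyphenyl ring. The hindered ether, the C2 stereocentre and the C5/C7 differentiation all remain.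
- Comparison: the magnesium-templated condensation is gentler and better precedented than the chosen benzannulation on its untested cyclobutenone. The chosen plan answers with a key step that solves the ether, ring A and the oxygen pattern at once.

**Alternative 3: symmetric aryloxyphenol and Friedel–Crafts closure of ring C.** The cut is C4–C4a. Forward, the (S)-3-aryl-3-aryloxypropanoic acid A6 is activated with (CF3CO)2O and acylates one of two equivalent ortho carbons, giving flavanone A7.

- Merits: no regiochemical question, and C4 arrives as the ketone. This is better than the chosen plan, which needs two oxidation steps, and fewer steps follow the key step.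
- Weak points: the ether must first be made at the di-ortho-substituted position of a 3,5-dimethoxyphenol. The benzylic β-aryloxy acid can ionise or eliminate to a cinnamate under acidic acylation, eroding C2. The intermolecular etherification that sets C2 is elimination-prone. One of two methyl ethers must be cleaved selectively at the end.
- Comparison: the ring closure itself is more predictable than the benzannulation. The chosen plan sets against it the unhindered formation of the ether, oxygens differentiated from the outset, and a stereocentre never exposed to strong acid.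

Key step: step 10

Remark: lithium and potassium salts that are only the conjugate bases of numbered compounds (enolate, acetylide, phenoxides) are formed and consumed in situ and are not numbered separately.

## Route

Step 1
Reactants: 1 2′,4′,6′-trihydroxyacetophenone
Product: 2 1-[2,4-bis(benzyloxy)-6-hydroxyphenyl]ethan-1-one
Conditions: BnBr (2.05 equiv), K2CO3, DMF, rt
Reagents that add atoms: benzyl bromide, BrCc1ccccc1
Why: Williamson etherification; after the para and one ortho hydroxyl are alkylated, the remaining ortho hydroxyl is hydrogen-bonded to the acetyl group and should stay free for the later ring closure.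

Step 2
Reactants: 2 1-[2,4-bis(benzyloxy)-6-hydroxyphenyl]ethan-1-one; 3 (4-formylphenoxy)acetic acid
Product: 4 (E)-chalcone acid, 2-{4-[3-(2,4-bis(benzyloxy)-6-hydroxyphenyl)-3-oxoprop-1-en-1-yl]phenoxy}acetic acid
Conditions: KOH (excess), EtOH/H2O, rt; then aq. HCl
Reagents that add atoms: none
Why: Claisen–Schmidt condensation; the acid travels as its carboxylate, insulated from the aldehyde by the OCH2 group, and aldol addition followed by E1cB dehydration should give the E-enone.

Step 3
Reactants: 4 (E)-chalcone acid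
Product: 5 flavone acid, 2-{4-[5,7-bis(benzyloxy)-4-oxo-4H-chromen-2-yl]phenoxy}acetic acid
Conditions: I2 (cat.), DMSO, 130 °C
Reagents that add atoms: none
Why: Iodine-catalysed oxidative cyclisation of a 2′-hydroxychalcone (oxa-Michael closure, then iodination–elimination with DMSO reoxidising HI), the standard flavone synthesis; benzyl ethers and the carboxylic acid should survive a short reaction time.

Step 4
Reactants: 6 chloroacetaldehyde dimethyl acetal
Product: 7 methoxyacetylene
Conditions: NaNH2 (3 equiv), liq. NH3, −33 °C; then cold aq. NaCl, distil into a cold trap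
Reagents that add atoms: none
Why: Twofold base-induced β-elimination (methanol, then HCl) gives the sodium acetylide, which is protonated on quenching; this is the classical preparation of the volatile ynol ether, used at once as a cold solution.

Step 5
Reactants: 5 flavone acid; 7 methoxyacetylene
Product: 10 5,7-bis(benzyloxy)-2-{4-[(2-methoxy-4-oxocyclobut-2-en-1-yl)oxy]phenyl}-4H-chromen-4-one (racemic), via acid chloride 8 (not isolated), via aryloxyketene 9 (not isolated)
Conditions: Me2C=C(Cl)NMe2, CH2Cl2, 0 °C → rt; then 7 (excess), Et3N (slow addition), CH2Cl2, 0 °C → rt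
Reagents that add atoms: none
Why: The chloroenamine makes the acid chloride under neutral conditions that leave the pyranone alone, and Et3N then gives the aryloxyketene. Ketene–ynol ether [2+2] cycloaddition is the standard route to 3-alkoxycyclobutenones; the unsubstituted alkyne carbon bonds to the ketene carbonyl carbon, placing OMe at C3 and the aryloxy carbon at C4.

Step 6
Reactants: 11 4′-(benzyloxy)acetophenone; 12 propargyl bromide
Product: 13 1-[4-(benzyloxy)phenyl]pent-4-yn-1-one
Conditions: LiN(iPr)2, THF, −78 °C; then 12, −78 → 0 °C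
Reagents that add atoms: none
Why: SN2 alkylation of the kinetic lithium enolate of an aryl methyl ketone; low temperature and a slight excess of ketone should limit dialkylation.

Step 7
Reactants: 13 1-[4-(benzyloxy)phenyl]pent-4-yn-1-one
Product: 14 (R)-1-[4-(benzyloxy)phenyl]pent-4-yn-1-ol
Conditions: (+)-Ipc2BCl, THF, −25 °C; then CH3CHO, 0 °C → rt; aq. NaOH
Reagents that add atoms: none
Why: Reagent-controlled asymmetric reduction with B-chlorodiisopinocampheylborane through a cyclic six-membered transition state. The reagent derived from (−)-α-pinene gives the (R)-carbinol from aryl alkyl ketones, with the aryl group as the large substituent. It has no B–H bond, so the terminal alkyne is untouched.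

Step 8
Reactants: 14 (R)-1-[4-(benzyloxy)phenyl]pent-4-yn-1-ol
Product: 15 (R)-{1-[4-(benzyloxy)phenyl]pent-4-yn-1-yl}oxy(tert-butyl)dimethylsilane
Conditions: TBSCl, imidazole, DMF, rt
Reagents that add atoms: tert-butyldimethylsilyl chloride, CC(C)(C)[Si](C)(C)Cl
Why: Standard silylation of a secondary alcohol; the ether masks the carbinol through the strongly basic and the thermal steps without touching the stereocentre.

Step 9
Reactants: 15 (R)-{1-[4-(benzyloxy)phenyl]pent-4-yn-1-yl}oxy(tert-butyl)dimethylsilane
Product: 17 (R)-siloxyalkyne, tert-butyl({1-[4-(benzyloxy)phenyl]-5-[(triisopropylsilyl)oxy]pent-4-yn-1-yl}oxy)dimethylsilane, via lithium ynolate 16 (not isolated)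
Conditions: LiN(SiMe3)2 (2.2 equiv), t-BuOOH (1.1 equiv), THF, −78 → 0 °C; then iPr3SiOTf, −78 °C
Reagents that add atoms: tert-butyl hydroperoxide, CC(C)(C)OO; triisopropylsilyl trifluoromethanesulfonate, CC(C)[Si](C(C)C)(C(C)C)OS(=O)(=O)C(F)(F)F
Why: Electrophilic oxygen transfer from lithium tert-butylperoxide to the lithium acetylide gives the ynolate, which the bulky silyl triflate traps on oxygen. This is an established route from terminal alkynes to triisopropylsiloxyalkynes; the remote silyl and benzyl ethers are inert to it.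

Step 10
Reactants: 10 4-aryloxy-3-methoxycyclobutenone; 17 (R)-siloxyalkyne
Product: 22 ring A phenol (C5–OH free; C8a–OSi(iPr)3; C7–OMe; C6–O–aryl; C4a–CH2CH2CH(OTBS)Ar with (R) carbinol), via vinylketene 18 (not isolated), via 4-vinylcyclobutenone 19 (not isolated), via dienylketene 20 (not isolated), via cyclohexadienone 21 (not isolated)
Conditions: toluene, 80 → 110 °C, sealed tube, 17 in slight excess
Reagents that add atoms: none
Why: Danheiser benzannulation in its siloxyalkyne form. Heating opens 10 by four-electron conrotatory electrocyclic cleavage of the C1–C4 bond, the C4 aryloxy donor turning outward and easing the opening, to give vinylketene 18. The electron-rich alkyne 17 attacks the ketene carbonyl carbon through its carbon remote from oxygen and closes the [2+2] adduct 19, so the side chain becomes C4a between the future C5 hydroxyl and the C8a siloxy group. 19 opens again in a reversible four-electron electrocyclic step, and only the isomer with the methoxyvinyl group turned toward the ketene, dienylketene 20, can go on. Ring A closes by six-electron disrotatory electrocyclisation of 20, joining the ketene carbon (C5) to the aryloxy-bearing terminus (C6) to give cyclohexadienone 21, which tautomerises to phenol 22. No stereocentre is created: the sp3 carbons of 19 and 21 are lost on aromatisation and the (R)-carbinol is a spectator. The closest established reactions are the benzannulation of alkyl- and aryl-substituted cyclobutenones with triisopropylsiloxyalkynes and the thermal opening of 3-alkoxy-4-oxy-substituted cyclobutenones to vinylketenes near 100 °C; a 3-methoxy-4-aryloxy substrate in the intermolecular reaction is untested. The step needs one orientation of alkyne addition, which the polarisation of both partners secures, and it leaves C5–OH free and C8a–O silylated, so the two meta oxygens are differentiated from the start.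

Step 11
Reactants: 22 ring A phenol
Product: 23 C5 benzyl ether of 22
Conditions: BnBr, K2CO3, Bu4NI (cat.), acetone, 50 °C
Reagents that add atoms: benzyl bromide, BrCc1ccccc1
Why: Williamson benzylation of the only free phenol; it keeps C5–O and C8a–O apart for the ring closure, and the aryl triisopropylsilyl ether should hold under anhydrous carbonate.

Step 12
Reactants: 23 C5 benzyl ether
Product: 24 phenol–carbinol (C8a–OH and (R)-configured benzylic OH free)
Conditions: Bu4NF (3 equiv), THF, 0 °C → rt; aq. NH4Cl
Reagents that add atoms: none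
Why: Fluoride cleaves both Si–O bonds (aryl triisopropylsilyl and alkyl tert-butyldimethylsilyl); benzyl ethers and the flavone are inert and the carbinol centre is not touched.

Step 13
Reactants: 24 phenol–carbinol
Product: 25 (2S)-flavan, 5,7-bis(benzyloxy)-2-[4-({(2S)-5-(benzyloxy)-2-[4-(benzyloxy)phenyl]-7-methoxychroman-6-yl}oxy)phenyl]-4H-chromen-4-one
Conditions: PPh3, DIAD, THF, 0 °C → rt
Reagents that add atoms: none
Why: Intramolecular Mitsunobu etherification; the C8a phenoxide displaces the oxyphosphonium group at the benzylic carbon in a six-membered SN2 closure with inversion, turning the (R)-carbinol into (2S). This closure is known for 1-aryl-3-(2-hydroxyaryl)propan-1-ols.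

Step 14
Reactants: 25 (2S)-flavan
Product: 26 (2S)-flavan-4-ol (both C4 epimers)
Conditions: DDQ (1.5 equiv), CH2Cl2/H2O (10:1), 0 °C → rt
Reagents that add atoms: water, O
Why: DDQ abstracts hydride from C4, the benzylic position of the tetraoxygenated ring A, giving a cation stabilised by O1, the C5 benzyloxy group and the C7 methoxyl; water captures it. Oxidative C4 functionalisation of flavans with an oxygenated ring A is known. C2 is not involved, and the uncontrolled C4 centre is removed in the next step.

Step 15
Reactants: 26 (2S)-flavan-4-ol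
Product: 27 protected (2S)-flavanone, 5,7-bis(benzyloxy)-2-[4-({(2S)-5-(benzyloxy)-2-[4-(benzyloxy)phenyl]-7-methoxy-4-oxochroman-6-yl}oxy)phenyl]-4H-chromen-4-one
Conditions: Dess–Martin periodinane, NaHCO3, CH2Cl2, rt
Reagents that add atoms: none
Why: Dess–Martin oxidation of a secondary benzylic alcohol under buffered, non-basic conditions, so ring C cannot open by retro-oxa-Michael reaction and C2 should keep its configuration.

Step 16
Reactants: 27 protected (2S)-flavanone
Product: 28 CNP0269971.1, 5,7-dihydroxy-2-[4-({(2S)-5-hydroxy-2-(4-hydroxyphenyl)-7-methoxy-4-oxochroman-6-yl}oxy)phenyl]-4H-chromen-4-one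
Conditions: H2 (1 atm), Pd/C, EtOAc/THF, rt, stopped at full debenzylation
Reagents that add atoms: none
Why: Catalytic hydrogenolysis of four aryl benzyl ethers under neutral conditions, the usual last step for benzyl-protected flavonoids; neutrality protects the base-labile C2 centre, and low pressure and short contact time should spare the flavone double bond and the C2–O1 bond.

## Compound list

1 | 2′,4′,6′-trihydroxyacetophenone | CC(=O)c1c(O)cc(O)cc1O | starting material
2 | 1-[2,4-bis(benzyloxy)-6-hydroxyphenyl]ethan-1-one | CC(=O)c1c(O)cc(OCc2ccccc2)cc1OCc1ccccc1 | intermediate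
3 | (4-formylphenoxy)acetic acid | O=Cc1ccc(OCC(=O)O)cc1 | starting material
4 | 2-{4-[(E)-3-(2,4-bis(benzyloxy)-6-hydroxyphenyl)-3-oxoprop-1-en-1-yl]phenoxy}acetic acid | OC(=O)COc1ccc(/C=C/C(=O)c2c(O)cc(OCc3ccccc3)cc2OCc2ccccc2)cc1 | intermediate
5 | 2-{4-[5,7-bis(benzyloxy)-4-oxo-4H-chromen-2-yl]phenoxy}acetic acid | OC(=O)COc1ccc(cc1)-c1cc(=O)c2c(OCc3ccccc3)cc(OCc3ccccc3)cc2o1 | intermediate
6 | chloroacetaldehyde dimethyl acetal (2-chloro-1,1-dimethoxyethane) | COC(CCl)OC | starting material
7 | methoxyacetylene (methoxyethyne) | COC#C | intermediate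
8 | 2-{4-[5,7-bis(benzyloxy)-4-oxo-4H-chromen-2-yl]phenoxy}acetyl chloride | ClC(=O)COc1ccc(cc1)-c1cc(=O)c2c(OCc3ccccc3)cc(OCc3ccccc3)cc2o1 | intermediate
9 | 2-{4-[5,7-bis(benzyloxy)-4-oxo-4H-chromen-2-yl]phenoxy}ethen-1-one (aryloxyketene) | O=C=COc1ccc(cc1)-c1cc(=O)c2c(OCc3ccccc3)cc(OCc3ccccc3)cc2o1 | intermediate
10 | 5,7-bis(benzyloxy)-2-{4-[(2-methoxy-4-oxocyclobut-2-en-1-yl)oxy]phenyl}-4H-chromen-4-one (racemic) | COC1=CC(=O)C1Oc1ccc(cc1)-c1cc(=O)c2c(OCc3ccccc3)cc(OCc3ccccc3)cc2o1 | intermediate
11 | 4′-(benzyloxy)acetophenone | CC(=O)c1ccc(OCc2ccccc2)cc1 | starting material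
12 | propargyl bromide (3-bromoprop-1-yne) | BrCC#C | starting material
13 | 1-[4-(benzyloxy)phenyl]pent-4-yn-1-one | C#CCCC(=O)c1ccc(OCc2ccccc2)cc1 | intermediate
14 | (R)-1-[4-(benzyloxy)phenyl]pent-4-yn-1-ol | C#CCC[C@@H](O)c1ccc(OCc2ccccc2)cc1 | intermediate
15 | (R)-{1-[4-(benzyloxy)phenyl]pent-4-yn-1-yl}oxy(tert-butyl)dimethylsilane | C#CCC[C@@H](O[Si](C)(C)C(C)(C)C)c1ccc(OCc2ccccc2)cc1 | intermediate
16 | lithium (R)-5-[4-(benzyloxy)phenyl]-5-[(tert-butyldimethylsilyl)oxy]pent-1-yn-1-olate | [Li]OC#CCC[C@@H](O[Si](C)(C)C(C)(C)C)c1ccc(OCc2ccccc2)cc1 | intermediate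
17 | (R)-tert-butyl({1-[4-(benzyloxy)phenyl]-5-[(triisopropylsilyl)oxy]pent-4-yn-1-yl}oxy)dimethylsilane | CC(C)[Si](OC#CCC[C@@H](O[Si](C)(C)C(C)(C)C)c1ccc(OCc2ccccc2)cc1)(C(C)C)C(C)C | intermediate
18 | (3Z)-4-aryloxy-3-methoxybuta-1,3-dien-1-one, aryl = 4-[5,7-bis(benzyloxy)-4-oxo-4H-chromen-2-yl]phenyl (vinylketene) | O=C=C/C(OC)=C/Oc1ccc(cc1)-c1cc(=O)c2c(OCc3ccccc3)cc(OCc3ccccc3)cc2o1 | intermediate
19 | 4-[(Z)-2-aryloxy-1-methoxyvinyl]-2-{(3R)-3-[4-(benzyloxy)phenyl]-3-[(tert-butyldimethylsilyl)oxy]propyl}-3-[(triisopropylsilyl)oxy]cyclobut-2-en-1-one, aryl as in 18 (ring carbon C4 unassigned) | O=C1C(CC[C@@H](O[Si](C)(C)C(C)(C)C)c2ccc(OCc3ccccc3)cc2)=C(O[Si](C(C)C)(C(C)C)C(C)C)C1/C(OC)=C/Oc1ccc(cc1)-c1cc(=O)c2c(OCc3ccccc3)cc(OCc3ccccc3)cc2o1 | intermediate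
20 | (3E,5Z)-6-aryloxy-2-{(3R)-3-[4-(benzyloxy)phenyl]-3-[(tert-butyldimethylsilyl)oxy]propyl}-5-methoxy-3-[(triisopropylsilyl)oxy]hexa-1,3,5-trien-1-one, aryl as in 18 (dienylketene) | O=C=C(CC[C@@H](O[Si](C)(C)C(C)(C)C)c1ccc(OCc2ccccc2)cc1)/C(O[Si](C(C)C)(C(C)C)C(C)C)=C\C(OC)=C\Oc1ccc(cc1)-c1cc(=O)c2c(OCc3ccccc3)cc(OCc3ccccc3)cc2o1 | intermediate
21 | 6-aryloxy-2-{(3R)-3-[4-(benzyloxy)phenyl]-3-[(tert-butyldimethylsilyl)oxy]propyl}-5-methoxy-3-[(triisopropylsilyl)oxy]cyclohexa-2,4-dien-1-one, aryl as in 18 (ring carbon C6 unassigned) | O=C1C(CC[C@@H](O[Si](C)(C)C(C)(C)C)c2ccc(OCc3ccccc3)cc2)=C(O[Si](C(C)C)(C(C)C)C(C)C)C=C(OC)C1Oc1ccc(cc1)-c1cc(=O)c2c(OCc3ccccc3)cc(OCc3ccccc3)cc2o1 | intermediate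
22 | 5,7-bis(benzyloxy)-2-[4-({3-[(3R)-3-[4-(benzyloxy)phenyl]-3-[(tert-butyldimethylsilyl)oxy]propyl]-2-hydroxy-6-methoxy-4-[(triisopropylsilyl)oxy]phenyl}oxy)phenyl]-4H-chromen-4-one | COc1cc(O[Si](C(C)C)(C(C)C)C(C)C)c(CC[C@@H](O[Si](C)(C)C(C)(C)C)c2ccc(OCc3ccccc3)cc2)c(O)c1Oc1ccc(cc1)-c1cc(=O)c2c(OCc3ccccc3)cc(OCc3ccccc3)cc2o1 | intermediate
23 | 5,7-bis(benzyloxy)-2-[4-({2-(benzyloxy)-3-[(3R)-3-[4-(benzyloxy)phenyl]-3-[(tert-butyldimethylsilyl)oxy]propyl]-6-methoxy-4-[(triisopropylsilyl)oxy]phenyl}oxy)phenyl]-4H-chromen-4-one | COc1cc(O[Si](C(C)C)(C(C)C)C(C)C)c(CC[C@@H](O[Si](C)(C)C(C)(C)C)c2ccc(OCc3ccccc3)cc2)c(OCc2ccccc2)c1Oc1ccc(cc1)-c1cc(=O)c2c(OCc3ccccc3)cc(OCc3ccccc3)cc2o1 | intermediate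
24 | 5,7-bis(benzyloxy)-2-[4-({2-(benzyloxy)-3-[(3R)-3-[4-(benzyloxy)phenyl]-3-hydroxypropyl]-4-hydroxy-6-methoxyphenyl}oxy)phenyl]-4H-chromen-4-one | COc1cc(O)c(CC[C@@H](O)c2ccc(OCc3ccccc3)cc2)c(OCc2ccccc2)c1Oc1ccc(cc1)-c1cc(=O)c2c(OCc3ccccc3)cc(OCc3ccccc3)cc2o1 | intermediate
25 | 5,7-bis(benzyloxy)-2-[4-({(2S)-5-(benzyloxy)-2-[4-(benzyloxy)phenyl]-7-methoxychroman-6-yl}oxy)phenyl]-4H-chromen-4-one | COc1cc2c(c(OCc3ccccc3)c1Oc1ccc(-c3cc(=O)c4c(OCc5ccccc5)cc(OCc5ccccc5)cc4o3)cc1)CC[C@@H](c1ccc(OCc3ccccc3)cc1)O2 | intermediate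
26 | 5,7-bis(benzyloxy)-2-[4-({(2S)-5-(benzyloxy)-2-[4-(benzyloxy)phenyl]-4-hydroxy-7-methoxychroman-6-yl}oxy)phenyl]-4H-chromen-4-one (C4 epimers) | COc1cc2c(c(OCc3ccccc3)c1Oc1ccc(-c3cc(=O)c4c(OCc5ccccc5)cc(OCc5ccccc5)cc4o3)cc1)C(O)C[C@@H](c1ccc(OCc3ccccc3)cc1)O2 | intermediate
27 | 5,7-bis(benzyloxy)-2-[4-({(2S)-5-(benzyloxy)-2-[4-(benzyloxy)phenyl]-7-methoxy-4-oxochroman-6-yl}oxy)phenyl]-4H-chromen-4-one | COc1cc2c(c(OCc3ccccc3)c1Oc1ccc(-c3cc(=O)c4c(OCc5ccccc5)cc(OCc5ccccc5)cc4o3)cc1)C(=O)C[C@@H](c1ccc(OCc3ccccc3)cc1)O2 | intermediate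
28 | 5,7-dihydroxy-2-[4-({(2S)-5-hydroxy-2-(4-hydroxyphenyl)-7-methoxy-4-oxochroman-6-yl}oxy)phenyl]-4H-chromen-4-one (CNP0269971.1) | COc1cc2c(c(O)c1Oc1ccc(-c3cc(=O)c4c(O)cc(O)cc4o3)cc1)C(=O)C[C@@H](c1ccc(O)cc1)O2 | target

## Step count and uncertain steps

Total: 16 steps. Longest linear sequence: 11 steps (1, 2, 3, 5, 10–16; the alkyne branch 6–9 followed by 10–16 is equally long).

**Step 10 (key step).** The 3-methoxy group makes 10 a vinylogous ester, which may slow the electrocyclic opening until the temperature needed exceeds what the siloxyalkyne tolerates. The vinylketene may also be lost to dimerisation or to acylation of the product phenol. Fallback: generate the same vinylketene at or below room temperature by 1,4-dehydrochlorination instead of ring opening. It sets out from acid 5, through its chloride 8, and rejoins the route at vinylketene 18.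
- Acylation of the lithium enolate of methyl acetate (LiN(iPr)2, THF, −78 °C) with 8 would give methyl 4-aryloxy-3-oxobutanoate F1 (aryl = 4-[5,7-bis(benzyloxy)-4-oxo-4H-chromen-2-yl]phenyl).
- HC(OMe)3 with catalytic H2SO4 in MeOH would give methyl (E)-4-aryloxy-3-methoxybut-2-enoate F2.
- LiOH in aqueous THF would give (E)-4-aryloxy-3-methoxybut-2-enoic acid F3.
- The chloroenamine of step 5 would give (E)-4-aryloxy-3-methoxybut-2-enoyl chloride F4, which is not isolated.
- Slow addition of Et3N in the presence of 17 removes the γ-hydrogen and chloride to give 18, which goes on through 19, 20 and 21 to 22 on gentle warming.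

**Step 5.** The monosubstituted aryloxyketene may dimerise or oligomerise faster than it adds to the volatile, unstable methoxyacetylene. Fallback: starting again from 5 (through 8 and 9), trap the ketene with commercial 1,1-dimethoxyethene in a [2+2] cycloaddition to give 2-aryloxy-3,3-dimethoxycyclobutan-1-one F5. Loss of methanol on silica gel or with a trace of acid returns to 10. This also removes the need for step 4.

**Step 14.** Loss of the C3 proton from the C4 cation may outrun capture by water, giving the flav-3-ene and products of further oxidation. Competing hydride abstraction at C2, which is a para-alkoxybenzylic ether position, would destroy the stereocentre. Fallback: make the elimination the intended reaction. From 25, one equivalent of DDQ in dry dioxane would give the (2S)-flav-3-ene F6. Mukaiyama hydration (Co(acac)2, PhSiH3, O2, THF/iPrOH) would place oxygen at the benzylic C4 and return to 26.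

**Step 13.** The oxyphosphonium intermediate at the para-benzyloxybenzylic carbon may ionise before substitution. That would erode the enantiomeric purity at C2 or give the styrene by elimination. Fallback: set C2 by catalytic hydrogenation after ring closure instead of by SN2. It sets out from 23 and returns at 25.
- HF·pyridine (THF, 0 °C) would remove only the alkyl silyl ether to give the secondary alcohol F7.
- Dess–Martin periodinane would give the aryl ketone F8.
- Bu4NF would free the phenol to give the hydroxy ketone F9.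
- Catalytic p-TsOH in toluene with removal of water would cyclodehydrate F9 to the 2-aryl-4H-chromene F10.
- Asymmetric hydrogenation of this enol ether with a cationic iridium phosphinooxazoline catalyst, [Ir(cod)(L)]B[C6H3(CF3)2]4, with the ligand enantiomer chosen for (2S), would give 25. Such catalysts do not cleave benzyl ethers.

**Step 16.** Hydrogenation may not stop at debenzylation: the flavone C2=C3 bond may be saturated, or the benzylic C2–O1 bond of ring C cleaved to the dihydrochalcone. Fallback: from 27, replace reduction by Lewis-acid ether cleavage with BCl3 and pentamethylbenzene as benzyl-cation scavenger (CH2Cl2, −78 °C), which gives 28 directly. At that temperature the non-chelated C7 methyl ether should persist.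

## Further compounds

F1 | step 10 | methyl 4-{4-[5,7-bis(benzyloxy)-4-oxo-4H-chromen-2-yl]phenoxy}-3-oxobutanoate | COC(=O)CC(=O)COc1ccc(cc1)-c1cc(=O)c2c(OCc3ccccc3)cc(OCc3ccccc3)cc2o1
F2 | step 10 | methyl (E)-4-{4-[5,7-bis(benzyloxy)-4-oxo-4H-chromen-2-yl]phenoxy}-3-methoxybut-2-enoate | COC(=O)/C=C(/OC)COc1ccc(cc1)-c1cc(=O)c2c(OCc3ccccc3)cc(OCc3ccccc3)cc2o1
F3 | step 10 | (E)-4-{4-[5,7-bis(benzyloxy)-4-oxo-4H-chromen-2-yl]phenoxy}-3-methoxybut-2-enoic acid | OC(=O)/C=C(/OC)COc1ccc(cc1)-c1cc(=O)c2c(OCc3ccccc3)cc(OCc3ccccc3)cc2o1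
F4 | step 10 | (E)-4-{4-[5,7-bis(benzyloxy)-4-oxo-4H-chromen-2-yl]phenoxy}-3-methoxybut-2-enoyl chloride | ClC(=O)/C=C(/OC)COc1ccc(cc1)-c1cc(=O)c2c(OCc3ccccc3)cc(OCc3ccccc3)cc2o1
F5 | step 5 | 2-{4-[5,7-bis(benzyloxy)-4-oxo-4H-chromen-2-yl]phenoxy}-3,3-dimethoxycyclobutan-1-one (racemic) | COC1(OC)CC(=O)C1Oc1ccc(cc1)-c1cc(=O)c2c(OCc3ccccc3)cc(OCc3ccccc3)cc2o1
F6 | step 14 | 5,7-bis(benzyloxy)-2-[4-({(2S)-5-(benzyloxy)-2-[4-(benzyloxy)phenyl]-7-methoxy-2H-chromen-6-yl}oxy)phenyl]-4H-chromen-4-one | COc1cc2c(c(OCc3ccccc3)c1Oc1ccc(-c3cc(=O)c4c(OCc5ccccc5)cc(OCc5ccccc5)cc4o3)cc1)C=C[C@@H](c1ccc(OCc3ccccc3)cc1)O2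
F7 | step 13 | 5,7-bis(benzyloxy)-2-[4-({2-(benzyloxy)-3-[(3R)-3-[4-(benzyloxy)phenyl]-3-hydroxypropyl]-6-methoxy-4-[(triisopropylsilyl)oxy]phenyl}oxy)phenyl]-4H-chromen-4-one | COc1cc(O[Si](C(C)C)(C(C)C)C(C)C)c(CC[C@@H](O)c2ccc(OCc3ccccc3)cc2)c(OCc2ccccc2)c1Oc1ccc(cc1)-c1cc(=O)c2c(OCc3ccccc3)cc(OCc3ccccc3)cc2o1
F8 | step 13 | 5,7-bis(benzyloxy)-2-[4-({2-(benzyloxy)-3-{3-[4-(benzyloxy)phenyl]-3-oxopropyl}-6-methoxy-4-[(triisopropylsilyl)oxy]phenyl}oxy)phenyl]-4H-chromen-4-one | COc1cc(O[Si](C(C)C)(C(C)C)C(C)C)c(CCC(=O)c2ccc(OCc3ccccc3)cc2)c(OCc2ccccc2)c1Oc1ccc(cc1)-c1cc(=O)c2c(OCc3ccccc3)cc(OCc3ccccc3)cc2o1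
F9 | step 13 | 5,7-bis(benzyloxy)-2-[4-({2-(benzyloxy)-3-{3-[4-(benzyloxy)phenyl]-3-oxopropyl}-4-hydroxy-6-methoxyphenyl}oxy)phenyl]-4H-chromen-4-one | COc1cc(O)c(CCC(=O)c2ccc(OCc3ccccc3)cc2)c(OCc2ccccc2)c1Oc1ccc(cc1)-c1cc(=O)c2c(OCc3ccccc3)cc(OCc3ccccc3)cc2o1
F10 | step 13 | 5,7-bis(benzyloxy)-2-[4-({5-(benzyloxy)-2-[4-(benzyloxy)phenyl]-7-methoxy-4H-chromen-6-yl}oxy)phenyl]-4H-chromen-4-one | COc1cc2c(c(OCc3ccccc3)c1Oc1ccc(-c3cc(=O)c4c(OCc5ccccc5)cc(OCc5ccccc5)cc4o3)cc1)CC=C(c1ccc(OCc3ccccc3)cc1)O2
F0 | step 16 | none | none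
A1 | alternative 1 | 3,5-bis(benzyloxy)-2-iodophenol | Oc1cc(OCc2ccccc2)cc(OCc2ccccc2)c1I
A2 | alternative 1 | tert-butyl({(2S,4S)-2-[4-(benzyloxy)phenyl]-6-(4-ethynylphenoxy)-5,7-dimethoxychroman-4-yl}oxy)dimethylsilane | CC(C)(C)[Si](C)(C)O[C@H]1C[C@@H](c2ccc(OCc3ccccc3)cc2)Oc2cc(OC)c(Oc3ccc(cc3)C#C)c(OC)c12
A3 | alternative 1 | 5,7-bis(benzyloxy)-2-[4-({(2S,4S)-2-[4-(benzyloxy)phenyl]-4-[(tert-butyldimethylsilyl)oxy]-5,7-dimethoxychroman-6-yl}oxy)phenyl]-4H-chromen-4-one | CC(C)(C)[Si](C)(C)O[C@H]1C[C@@H](c2ccc(OCc3ccccc3)cc2)Oc2cc(OC)c(Oc3ccc(cc3)-c3cc(=O)c4c(OCc5ccccc5)cc(OCc5ccccc5)cc4o3)c(OC)c12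
A4 | alternative 2 | methyl 4-[6-(4-{[4-(benzyloxy)-2,6-dimethoxyphenyl]oxy}phenyl)-4-oxo-4H-pyran-2-yl]-3-oxobutanoate | COC(=O)CC(=O)Cc1cc(=O)cc(o1)-c1ccc(Oc2c(OC)cc(OCc3ccccc3)cc2OC)cc1
A5 | alternative 2 | 2-(4-{[4-(benzyloxy)-2,6-dimethoxyphenyl]oxy}phenyl)-5,7-dihydroxy-4H-chromen-4-one | Oc1cc(O)c2c(c1)oc(cc2=O)-c1ccc(Oc2c(OC)cc(OCc3ccccc3)cc2OC)cc1
A6 | alternative 3 | (3S)-3-(4-acetoxyphenyl)-3-[4-({4-[5,7-bis(benzyloxy)-4-oxo-4H-chromen-2-yl]phenyl}oxy)-3,5-dimethoxyphenoxy]propanoic acid | OC(=O)C[C@@H](c1ccc(OC(C)=O)cc1)Oc1cc(OC)c(Oc2ccc(-c3cc(=O)c4c(OCc5ccccc5)cc(OCc5ccccc5)cc4o3)cc2)c(OC)c1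
A7 | alternative 3 | 4-[(2S)-6-({4-[5,7-bis(benzyloxy)-4-oxo-4H-chromen-2-yl]phenyl}oxy)-5,7-dimethoxy-4-oxochroman-2-yl]phenyl acetate | COc1cc2c(c(OC)c1Oc1ccc(-c3cc(=O)c4c(OCc5ccccc5)cc(OCc5ccccc5)cc4o3)cc1)C(=O)C[C@@H](c1ccc(OC(C)=O)cc1)O2
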